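Slowness was what I read first: at 10.0 min the green run still held 99% of its substrate and the violet run 100%, so I treated that time as a lag and started my clock τ at its end.

the same everywhere: substrate 13 mM
- green: reagent 1 equiv (in portions, 4); run made earlier; portions every 2.0 min
- violet: reagent 2.2 equiv (in portions, 4); run made earlier; portions every 2.0 min
- alpha: reagent 1.50 equiv (in portions, 4); the portions of reagent follow each other after 2.0 min, the first at the start; time 1.0 h
- zeta: reagent 1.50 equiv (in portions, 4); the portions of reagent follow each other after 2.0 min, the first at the start; time 3.0 h

- green (time / min: target / %, substrate / %): 10.0: 0, 99; 20.0: 1, 96; 30.0: 7, 93; 40.0: 12, 85; 50.0: 13, 81; 60.0: 21, 76; 80.0: 30, 65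
- violet (time / min: target / %, substrate / %): 10.0: 2, 100; 20.0: 12, 84; 30.0: 22, 71; 40.0: 35, 61; 50.0: 47, 55; 60.0: 53, 44; 80.0: 62, 33

(standard deviation of a reading: 1.5 percentage points)

- which of the two there is more of at the end, counted by the substrate in each, alpha (target / side product)
- which of the two there is more of at the end, counted by the substrate in each, zeta (target / side product)
- final target, as a percentage of the substrate charged, in alpha
- final target, as a percentage of the substrate charged, in zeta

- percent here means substrate units held: one side product counts as two
- the numbers in the tables scatter with a standard deviation of 1.5 percentage points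
- a reading or a percentage of target counts all its forms, free or not

I turned the question round and asked what side product would need in order to lead in alpha or zeta. Percent here counts substrate units, so the gap left by substrate and target is the side product. I defined the side share φ as that gap over the substrate consumed, the complement of the selectivity. Pooled over both runs at 80.0 min, it read 0.0980, from readings that scatter by 1.5 percentage points. Side product leads past φ = 0.5, which is 5.10 times that reading.

For the substrate consumed, let a be the fraction left and r the equivalents of reagent, which I took as used one to one. Then da/dτ = −κa(a + r − 1) integrates to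

a = (r − 1) / (r·exp[(r − 1)κτ] − 1)

With the limit a = 1/(1 + κτ) for green, where r = 1, the last readings gave κ = 0.00769 min⁻¹ in green and 0.00887 min⁻¹ in violet, and I took the mean, 0.00828 min⁻¹. My reckoning was then:

alpha: a = 59.2%, target (1 − φ)(1 − a) = 36.8%, side product φ(1 − a) = 4.00%

zeta: a = 24.6%, target 68.0%, side product 7.39%

The forecast gave 36% (30% to 42%) for alpha and 67% (55% to 77%) for zeta, with target ahead in both; mine differed from these by 0.80 points and 1 point. Its words were: “The extrapolation is uncertain, and target stays ahead in both.”

Alpha gave 35.1% target, crystals counted in, and 4.14% side product, a side share of 0.105. Zeta gave 67.5% and 9.71%, a share of 0.126.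

substrate + reagent → target (k = 7.60 × 10⁻⁴ L mol⁻¹ s⁻¹); substrate + reagent + target → 2 target (k = 8.80 L² mol⁻² s⁻¹); crystals ⇌ target, rate k3*(cs3 - [target]) while solid is left; crystals form when [target] > cs3 (solubility = 1.10 mM, k = 0.0340 s⁻¹); substrate + target → side product (k = 0.00920 L mol⁻¹ s⁻¹) The neighbour was alpha left until 2.5 h, where the same lines gave a = 29.8%, target 63.3% and side product 6.88%. That flask held 28% substrate, 62.9% target and 8.78% side product, a side share of 0.122.

(The numbers in the tables were computed from invented constants; noise was put on by code.)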